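All constants are assumed; the rest is arithmetic.

In this closed flask the charge stays whole: whatever leaves the starting material stands as target, crystals, isomer of the product or quenched substrate.

    starting material ⇌ target (K1 = 0.42, k1 = 0.022 s⁻¹)
    starting material ⇌ isomer of the product (K2 = 140, k2 = 0.0073 s⁻¹)
    crystals ⇌ target, rate k3*(cs3 - [target]) while solid is left; crystals form when [target] > cs3 (cs3 = 0.68 mM, k3 = 0.022 s⁻¹)
    starting material + protic impurity → quenched substrate (k4 = 0.15 L mol⁻¹ s⁻¹)

starting material 0.050 M; protic impurity 0.0100 M; time 25 min

- for target the crystals are counted in
- as a solid, counted per litre of solution: crystals
- run time (flask): 25 min

* how much target and crystals together there is at 25 min, in percent of the starting material charged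
* the change that raises the amount of target and crystals together at 25 min, in percent of the starting material charged most ("none" if none brings more than 2 percentage points) (south-east / north-west / none)
* amount of target and crystals together at 25 min, in percent of the starting material charged, after north-west

- south-east: doubling the solubility in step 3, all else as stated
- north-west: doubling the dissolution coefficient of step 3, all else as stated

We reckon what stays in the crystals, not what is made. Step 3 has one law for growing and dissolving, so we write the crystals as a share of the charge won early, minus a steady leak times the time.

Starting material leaves by three doors. While crystals draw on it, and leaving the solubility aside, we take c(target) at 0.296 of c(starting material), so the crystal door is 0.390 min⁻¹. The isomer door is 0.44 min⁻¹. The quench door, with protic impurity held at its charge (pseudo-first-order), is 0.0900 min⁻¹. The crystals' share is their door over the sum of the three.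

Later, leaving the quench door aside, we let target that turns back to starting material go on to isomer with a chance of 0.249, a pull of 0.783 min⁻¹. Dissolving and pull act in series on the solubility, giving 0.334 mM min⁻¹: the crystal leak, the steady loss of crystals to isomer while solid is left.

Share won, lost by 25 min, and what stays in the crystals, which we take for target and crystals together:

- Flask: 42.5%, 16.7%, 25.8%
- South-east: 42.5%, 33.4%, 9.10%
- North-west: 53.3%, 20.5%, 32.8%

Reading down, south-east in our reckoning keeps the share and loses twice as much. North-west adds 11 percentage points to the share but 3.8 points to the loss, a smaller rise. Our choice is north-west.

The forecast gives 27%, above our figure, then 33% and north-west, holding that “the isomer sink drains solids”.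

The flask gives 27.3% and north-west 33.3%; north-west wins with 6 points, and south-east brings −18 points. In the flask, by 12.5 min starting material was down to 1.64%, with crystals at 34.2%. From then to 25.0 min starting material stood near 1.66% while crystals fell to 26.4% and isomer rose from 54.5% to 61.3%, target and crystals together falling 0.311 mM min⁻¹ against a leak of 0.334 mM min⁻¹. For the same flask stopped at 15 min, share minus leak gives 32.5%, and it holds 33.5% of target and crystals together.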